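**Retrosynthetic overview**

1. Target 20 ⇐ chromanol 18: the furan ring C is closed last, by desilylation and 5-exo attack of O11 on the C11a p-quinone methide/cation (C11a–O11 bond).
2. 18 ⇐ 16: [1,2]-Wittig ring contraction of a seven-membered 2,3-dihydro-5H-1,4-benzodioxepine to the pyran ring B; it makes C6a–C11a, the only C–C bond between the two aromatic halves. Enabling feature: C6a (benzylic to ring D) and C11a (benzylic to ring A, ortho to O5) can both hang on one ether oxygen, so C11a can be lithiated and C6a can migrate as a benzylic radical.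
3. 16 ⇐ 15 ⇐ 13 + 3: C11a–O by reductive etherification, O5–C6 by phenoxide opening of an (R)-aryloxirane; the C6a stereocentre comes from a CBS reduction.
4. Ring D/dimethylpyran block 10 from 2,4,5-trihydroxybenzaldehyde by two aromatic Claisen rearrangements; ring A block 3 from 5-bromo-2,4-dihydroxybenzaldehyde by Stille prenylation.
5. Ring order: dimethylpyran on ring D → 1,4-dioxepine (seven-membered) → pyran B (six-membered, by contraction) → furan C.

Key step: step 13

Assumption: pterocarpan numbering is used throughout (ring A with C1–C4a/C11b, pyran B = O5–C6–C6a–C11a–C11b–C4a, furan C with O11, ring D = C6b–C10a, dimethylpyran on C7/C8). Compound 18 is carried on as a mixture of C11a epimers because step 14 passes through the C11a cation.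

Abbreviations in names: prenyl = 3-methylbut-2-en-1-yl; TIPS = triisopropylsilyl; ArD = 2,2-dimethyl-7-prenyl-6,8-bis(TIPS-oxy)-2H-chromen-5-yl.

**Route**

Step 1
Reactants: 1 5-bromo-2,4-dihydroxybenzaldehyde
Product: 2 5-bromo-2-hydroxy-4-(TIPS-oxy)benzaldehyde
Conditions: TIPSCl, imidazole, DMF, 0 °C
Reagents that add atoms: triisopropylsilyl chloride, CC(C)[Si](Cl)(C(C)C)C(C)C
Why: Selective silylation: the 4-OH (para to the formyl group, not chelated) should react, while the 2-OH is held in the hydrogen bond to C=O.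

Step 2
Reactants: 2 5-bromo-2-hydroxy-4-(TIPS-oxy)benzaldehyde
Product: 3 2-hydroxy-5-prenyl-4-(TIPS-oxy)benzaldehyde
Conditions: tributyl(prenyl)stannane, Pd(PPh3)4 (5 mol%), DMF, 90 °C
Reagents that add atoms: tributyl(3-methylbut-2-en-1-yl)stannane, CCCC[Sn](CCCC)(CCCC)CC=C(C)C
Why: Stille coupling should replace Br by the linear prenyl group (transfer through the α-carbon of the allylstannane); no fluoride or base is present, so the silyl ether and the chelated phenol survive.

Step 3
Reactants: 4 2,4,5-trihydroxybenzaldehyde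
Product: 5 2,5-dihydroxy-4-[(2-methylbut-3-yn-2-yl)oxy]benzaldehyde
Conditions: 3-chloro-3-methylbut-1-yne (1.1 equiv), K2CO3 (1.0 equiv), KI, CuI (cat.), acetone, 45 °C, argon
Reagents that add atoms: 3-chloro-3-methylbut-1-yne, CC(C)(Cl)C#C
Why: Copper-assisted O-propargylation with one equivalent of base should take the most acidic phenol (4-OH, para to CHO), as with 2,4- and 3,4-dihydroxybenzaldehydes.

Step 4
Reactants: 5 2,5-dihydroxy-4-[(2-methylbut-3-yn-2-yl)oxy]benzaldehyde
Product: 6 2,5-dihydroxy-4-[(2-methylbut-3-en-2-yl)oxy]benzaldehyde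
Conditions: H2 (1 atm), Lindlar catalyst, quinoline, EtOAc, rt
Reagents that add atoms: none
Why: Lindlar semi-hydrogenation should stop at the 1,1-dimethylallyl ether and leave the aldehyde untouched.

Step 5
Reactants: 6 2,5-dihydroxy-4-[(2-methylbut-3-en-2-yl)oxy]benzaldehyde
Product: 7 2-hydroxy-4-[(2-methylbut-3-en-2-yl)oxy]-5-[(2-methylbut-3-yn-2-yl)oxy]benzaldehyde
Conditions: 3-chloro-3-methylbut-1-yne, K2CO3, KI, CuI (cat.), acetone, 45 °C, argon
Reagents that add atoms: 3-chloro-3-methylbut-1-yne, CC(C)(Cl)C#C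
Why: The same O-propargylation should now take the 5-OH, the only phenol that is not chelated to the formyl group.

Step 6
Reactants: 7 2-hydroxy-4-[(2-methylbut-3-en-2-yl)oxy]-5-[(2-methylbut-3-yn-2-yl)oxy]benzaldehyde
Product: 9 6,8-dihydroxy-2,2-dimethyl-7-prenyl-2H-chromene-5-carbaldehyde, via 2,4-dihydroxy-3-prenyl-5-[(2-methylbut-3-yn-2-yl)oxy]benzaldehyde 8 (not isolated)
Conditions: N,N-diethylaniline, 110 °C, then 150 °C
Reagents that add atoms: none
Why: Two aromatic Claisen rearrangements in one heating: the 1,1-dimethylallyl ether should give the C-prenyl group at the only free ortho carbon, then the propargyl ether should rearrange to its only free ortho carbon and close the 2,2-dimethyl-2H-chromene by 1,5-H shift and oxa-6π electrocyclisation.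

Step 7
Reactants: 9 6,8-dihydroxy-2,2-dimethyl-7-prenyl-2H-chromene-5-carbaldehyde
Product: 10 2,2-dimethyl-7-prenyl-6,8-bis(TIPS-oxy)-2H-chromene-5-carbaldehyde (ArD–CHO)
Conditions: TIPSOTf (2.4 equiv), 2,6-lutidine, CH2Cl2, 0 °C to rt
Reagents that add atoms: triisopropylsilyl triflate, CC(C)[Si](OS(=O)(=O)C(F)(F)F)(C(C)C)C(C)C
Why: The silyl triflate should silylate both phenols, including the chelated, flanked 6-OH; the bulky TIPS groups are chosen because they resist O-to-O migration and alkyllithiums later.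

Step 8
Reactants: 10 ArD–CHO
Product: 11 rac-2-chloro-1-(ArD)ethan-1-ol
Conditions: ICH2Cl, MeLi·LiBr, THF, −78 °C; AcOH, −78 °C
Reagents that add atoms: chloroiodomethane, ClCI
Why: Chloromethyllithium made in situ by iodine–lithium exchange should add to the aldehyde (carbenoid 1,2-addition); the cold acidic quench prevents epoxide closure.

Step 9
Reactants: 11 rac-2-chloro-1-(ArD)ethan-1-ol
Product: 12 2-chloro-1-(ArD)ethan-1-one
Conditions: Dess–Martin periodinane, CH2Cl2, 0 °C to rt
Reagents that add atoms: none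
Why: Dess–Martin oxidation of the secondary benzylic alcohol should leave the alkenes, silyl ethers and the C–Cl bond untouched.

Step 10
Reactants: 12 2-chloro-1-(ArD)ethan-1-one
Product: 13 (1R)-2-chloro-1-(ArD)ethan-1-ol
Conditions: (R)-Me-CBS (20 mol%), catecholborane, toluene, −78 to −40 °C; aqueous work-up
Reagents that add atoms: none
Why: Corey–Bakshi–Shibata reduction: the twisted, 2,6-disubstituted aryl group is the large and CH2Cl the small substituent, so the (R)-oxazaborolidine should deliver hydride to give the (R)-chlorohydrin; catecholborane does not hydroborate the alkenes at this temperature.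

Step 11
Reactants: 13 (1R)-2-chloro-1-(ArD)ethan-1-ol and 3 2-hydroxy-5-prenyl-4-(TIPS-oxy)benzaldehyde
Product: 15 2-[(2R)-2-(ArD)-2-hydroxyethoxy]-5-prenyl-4-(TIPS-oxy)benzaldehyde, via (2R)-2-(ArD)oxirane 14 (not isolated)
Conditions: Cs2CO3, DMF, 60 °C
Reagents that add atoms: none
Why: Base should close the epoxide (intramolecular Williamson, C6a untouched) and the phenoxide of 3 should open it by SN2 at the unhindered CH2, so the O5–C6 bond forms with the C6a configuration retained.

Step 12
Reactants: 15 2-[(2R)-2-(ArD)-2-hydroxyethoxy]-5-prenyl-4-(TIPS-oxy)benzaldehyde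
Product: 16 (3R)-3-(ArD)-7-prenyl-8-(TIPS-oxy)-2,3-dihydro-5H-1,4-benzodioxepine
Conditions: Et3SiH, TMSOTf (cat.), CH2Cl2, −78 to −40 °C
Reagents that add atoms: none
Why: Intramolecular reductive etherification (cyclic hemiacetal, oxocarbenium ion at C11a, hydride from the silane) should close the seven-membered ether without breaking the C6a–O bond.

Step 13
Reactants: 16 (3R)-3-(ArD)-7-prenyl-8-(TIPS-oxy)-2,3-dihydro-5H-1,4-benzodioxepine
Product: 18 (3R)-3-(ArD)-6-prenyl-7-(TIPS-oxy)-3,4-dihydro-2H-chromen-4-ol (mixture of C4 epimers), via the 5-lithio derivative of the benzodioxepine 17 (not isolated)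
Conditions: s-BuLi (1.3 equiv), THF, −78 °C, then −20 °C; H2O
Reagents that add atoms: none
Why: s-BuLi should remove a C11a proton (C5 of the dioxepine), which is benzylic to ring A, α to the ring oxygen and next to the chelating ortho ether oxygen O5, and on warming the α-oxybenzyllithium 17 should undergo the [1,2]-Wittig rearrangement: homolysis of the O–C6a bond to a ketyl radical anion at C11a and a benzylic radical at C6a, which stay tethered through C6–O5–ring A and recombine to the C6a–C11a bond. The closest known reaction type is the [1,2]-Wittig ring contraction of cyclic dibenzylic ethers (dihydrodibenzoxepine to 9,10-dihydrophenanthren-9-ol). Pyran ring B is closed by this 1,2-shift, that is, by contraction of the seven-membered 1,4-dioxepine, whose O4 becomes the exocyclic C11a alkoxide (radical-pair recombination between C6a and C11a, not cyclisation of an open chain). C6a should keep its R configuration (retention at the migrating carbon is the normal course of this rearrangement, helped here by the tether and by slow rotation of a radical that carries a 2,6-disubstituted aryl group), while C11a forms unselectively, which is harmless because step 14 ionises it. The step needs site-selective metalation at C11a and a 1,2- rather than an ortho-[2,3]-shift: ring D has no aromatic hydrogen and both its ortho positions are substituted, C6a–H and the prenyl CH2 groups are shielded by flanking OTIPS groups, and ring A C4–H sits next to a bulky, non-coordinating OTIPS group.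

Step 14
Reactants: 18 (3R)-3-(ArD)-6-prenyl-7-(TIPS-oxy)-3,4-dihydro-2H-chromen-4-ol
Product: 20 Lespecyrtin E3, (6aR,11aR), via (3R)-3-[6,8-dihydroxy-2,2-dimethyl-7-prenyl-2H-chromen-5-yl]-6-prenyl-3,4-dihydro-2H-chromene-4,7-diol 19 (not isolated)
Conditions: TBAF (3.5 equiv), THF, 0 °C; then AcOH, rt to 40 °C
Reagents that add atoms: none
Why: Fluoride should remove the three silyl groups, and in acetic acid the C11a–OH (para to the freed 3-OH, ortho to O5) should ionise to the p-quinone methide/benzylic cation, which the 2'-OH (O11) traps in a 5-exo closure; only the cis-fused furan is possible, so C6a (R) sets C11a (R), as in the acid cyclisation of 2'-hydroxyisoflavan-4-ols to pterocarpans.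

**Compound list**

1 | 5-bromo-2,4-dihydroxybenzaldehyde | O=Cc1cc(Br)c(O)cc1O | starting material
2 | 5-bromo-2-hydroxy-4-(TIPS-oxy)benzaldehyde | O=Cc1cc(Br)c(O[Si](C(C)C)(C(C)C)C(C)C)cc1O | intermediate
3 | 2-hydroxy-5-prenyl-4-(TIPS-oxy)benzaldehyde | O=Cc1cc(CC=C(C)C)c(O[Si](C(C)C)(C(C)C)C(C)C)cc1O | intermediate
4 | 2,4,5-trihydroxybenzaldehyde | O=Cc1cc(O)c(O)cc1O | starting material
5 | 2,5-dihydroxy-4-[(2-methylbut-3-yn-2-yl)oxy]benzaldehyde | O=Cc1cc(O)c(OC(C)(C)C#C)cc1O | intermediate
6 | 2,5-dihydroxy-4-[(2-methylbut-3-en-2-yl)oxy]benzaldehyde | O=Cc1cc(O)c(OC(C)(C)C=C)cc1O | intermediate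
7 | 2-hydroxy-4-[(2-methylbut-3-en-2-yl)oxy]-5-[(2-methylbut-3-yn-2-yl)oxy]benzaldehyde | O=Cc1cc(OC(C)(C)C#C)c(OC(C)(C)C=C)cc1O | intermediate
8 | 2,4-dihydroxy-3-prenyl-5-[(2-methylbut-3-yn-2-yl)oxy]benzaldehyde | O=Cc1cc(OC(C)(C)C#C)c(O)c(CC=C(C)C)c1O | intermediate (not isolated)
9 | 6,8-dihydroxy-2,2-dimethyl-7-prenyl-2H-chromene-5-carbaldehyde | O=Cc1c2C=CC(C)(C)Oc2c(O)c(CC=C(C)C)c1O | intermediate
10 | 2,2-dimethyl-7-prenyl-6,8-bis(TIPS-oxy)-2H-chromene-5-carbaldehyde | O=Cc1c2C=CC(C)(C)Oc2c(O[Si](C(C)C)(C(C)C)C(C)C)c(CC=C(C)C)c1O[Si](C(C)C)(C(C)C)C(C)C | intermediate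
11 | rac-2-chloro-1-(ArD)ethan-1-ol | OC(CCl)c1c2C=CC(C)(C)Oc2c(O[Si](C(C)C)(C(C)C)C(C)C)c(CC=C(C)C)c1O[Si](C(C)C)(C(C)C)C(C)C | intermediate
12 | 2-chloro-1-(ArD)ethan-1-one | O=C(CCl)c1c2C=CC(C)(C)Oc2c(O[Si](C(C)C)(C(C)C)C(C)C)c(CC=C(C)C)c1O[Si](C(C)C)(C(C)C)C(C)C | intermediate
13 | (1R)-2-chloro-1-(ArD)ethan-1-ol | O[C@@H](CCl)c1c2C=CC(C)(C)Oc2c(O[Si](C(C)C)(C(C)C)C(C)C)c(CC=C(C)C)c1O[Si](C(C)C)(C(C)C)C(C)C | intermediate
14 | (2R)-2-(ArD)oxirane | C1O[C@@H]1c1c2C=CC(C)(C)Oc2c(O[Si](C(C)C)(C(C)C)C(C)C)c(CC=C(C)C)c1O[Si](C(C)C)(C(C)C)C(C)C | intermediate (not isolated)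
15 | 2-[(2R)-2-(ArD)-2-hydroxyethoxy]-5-prenyl-4-(TIPS-oxy)benzaldehyde | O=Cc1cc(CC=C(C)C)c(O[Si](C(C)C)(C(C)C)C(C)C)cc1OC[C@H](O)c1c2C=CC(C)(C)Oc2c(O[Si](C(C)C)(C(C)C)C(C)C)c(CC=C(C)C)c1O[Si](C(C)C)(C(C)C)C(C)C | intermediate
16 | (3R)-3-(ArD)-7-prenyl-8-(TIPS-oxy)-2,3-dihydro-5H-1,4-benzodioxepine | C1Oc2cc(O[Si](C(C)C)(C(C)C)C(C)C)c(CC=C(C)C)cc2CO[C@@H]1c1c2C=CC(C)(C)Oc2c(O[Si](C(C)C)(C(C)C)C(C)C)c(CC=C(C)C)c1O[Si](C(C)C)(C(C)C)C(C)C | intermediate
17 | (3R)-3-(ArD)-5-lithio-7-prenyl-8-(TIPS-oxy)-2,3-dihydro-5H-1,4-benzodioxepine | C1Oc2cc(O[Si](C(C)C)(C(C)C)C(C)C)c(CC=C(C)C)cc2C([Li])O[C@@H]1c1c2C=CC(C)(C)Oc2c(O[Si](C(C)C)(C(C)C)C(C)C)c(CC=C(C)C)c1O[Si](C(C)C)(C(C)C)C(C)C | intermediate (not isolated)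
18 | (3R)-3-(ArD)-6-prenyl-7-(TIPS-oxy)-3,4-dihydro-2H-chromen-4-ol, C4 epimers | OC1c2cc(CC=C(C)C)c(O[Si](C(C)C)(C(C)C)C(C)C)cc2OC[C@H]1c1c2C=CC(C)(C)Oc2c(O[Si](C(C)C)(C(C)C)C(C)C)c(CC=C(C)C)c1O[Si](C(C)C)(C(C)C)C(C)C | intermediate
19 | (3R)-3-[6,8-dihydroxy-2,2-dimethyl-7-prenyl-2H-chromen-5-yl]-6-prenyl-3,4-dihydro-2H-chromene-4,7-diol, C4 epimers | OC1c2cc(CC=C(C)C)c(O)cc2OC[C@H]1c1c2C=CC(C)(C)Oc2c(O)c(CC=C(C)C)c1O | intermediate (not isolated)
20 | Lespecyrtin E3, (6aR,11aR) | CC(C)=CCc1cc2c(cc1O)OC[C@H]1c3c4c(c(O)c(CC=C(C)C)c3O[C@@H]21)OC(C)(C)C=C4 | target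

**Step count and risks**

Total step count: 14. Longest linear sequence: 12 steps (steps 3–14, from 4); the ring A block 3 (steps 1–2) enters at step 11.

Steps most likely to fail:

Step 13 (key step). The configuration at C6a may be partly lost if the C6a radical rotates within the tethered radical pair before it recombines, which would erode the enantiomeric purity of 18 and 20. The fallback replaces chirality transfer by catalyst control after the ring contraction. It sets out from 18, used as obtained (18 may then also be made from racemic 11 without steps 9 and 10). Dess–Martin oxidation should give the isoflavanone F1, whose C3 (= C6a) is epimerisable. Asymmetric transfer hydrogenation under dynamic kinetic resolution (RuCl[(R,R)-TsDPEN](p-cymene), HCO2H/Et3N), the known route from isoflavanones to cis-isoflavan-4-ols, should then give the cis-(3R,4R) alcohol. This is one stereoisomer of 18, so the fallback comes back to the route at 18 and continues with step 14.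

Step 10. Hydride delivery to the twisted, 2,6-disubstituted aryl ketone may be slow or poorly face-selective. The fallback uses kinetic resolution instead of asymmetric reduction and sets out from racemic 11 (step 9 is then not needed). KOtBu in THF at 0 °C should close the racemic oxirane F2. Hydrolytic kinetic resolution with (R,R)-(salen)Co(III)OAc and 0.55 equiv of water should hydrolyse the (S)-epoxide to the (S)-diol F3 and leave the (R)-epoxide; the catalyst enantiomer is chosen by the usual preference with terminal epoxides. The (R)-epoxide is 14, where the fallback comes back to the route; it is then opened with 3 and Cs2CO3 as in step 11.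

Step 12. Under the Lewis acid the electron-rich benzylic C–O bonds may ionise, which would lead to over-reduction at C11a or erosion at C6a, and the prenyl and chromene alkenes may be protonated. The fallback closes the ring under basic conditions and sets out from 15. NaBH4 in MeOH/THF at 0 °C should reduce the aldehyde to the diol F4. NaH (2.2 equiv) followed by TsCl (1.0 equiv) in THF, 0 °C to rt, should sulfonylate the unhindered primary benzylic alkoxide, which the C6a alkoxide displaces in an intramolecular Williamson reaction. This gives 16, where the fallback comes back to the route.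

Further compounds
F1 | step 13 | 3-(ArD)-6-prenyl-7-(TIPS-oxy)-2,3-dihydro-4H-chromen-4-one (isoflavanone, C3 epimerisable) | O=C1c2cc(CC=C(C)C)c(O[Si](C(C)C)(C(C)C)C(C)C)cc2OCC1c1c2C=CC(C)(C)Oc2c(O[Si](C(C)C)(C(C)C)C(C)C)c(CC=C(C)C)c1O[Si](C(C)C)(C(C)C)C(C)C
F2 | step 10 | rac-2-(ArD)oxirane | C1OC1c1c2C=CC(C)(C)Oc2c(O[Si](C(C)C)(C(C)C)C(C)C)c(CC=C(C)C)c1O[Si](C(C)C)(C(C)C)C(C)C
F3 | step 10 | (1S)-1-(ArD)ethane-1,2-diol | OC[C@@H](O)c1c2C=CC(C)(C)Oc2c(O[Si](C(C)C)(C(C)C)C(C)C)c(CC=C(C)C)c1O[Si](C(C)C)(C(C)C)C(C)C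
F4 | step 12 | (1R)-1-(ArD)-2-[2-(hydroxymethyl)-4-prenyl-5-(TIPS-oxy)phenoxy]ethan-1-ol | OCc1cc(CC=C(C)C)c(O[Si](C(C)C)(C(C)C)C(C)C)cc1OC[C@H](O)c1c2C=CC(C)(C)Oc2c(O[Si](C(C)C)(C(C)C)C(C)C)c(CC=C(C)C)c1O[Si](C(C)C)(C(C)C)C(C)C
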